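The route rests on cutting the C2–C3 bond of the dihydrofuran ring. C3 is a benzylic carbinol carbon, and C2 carries O1 plus a 1-formylvinyl arm that traces back to an acetyl group, so C2–C3 is the bond of an aldol between an aryloxy ketone and an ortho formyl group. One amine-catalysed intramolecular aldol forms this bond, closes the O1–C2–C3–C3a–C7a ring and sets both ring stereocentres, cis and in the absolute sense. Its precursor is achiral: the ether of 5-bromosalicylaldehyde with chloroacetone, whose bromine at the future C5 later becomes the acyloxyethyl side chain.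

Key step: step 2

Remark: the sense of induction in step 2 is taken from the acid-directed enamine model, by which L-proline would give the (2S,3R) antipode; D-proline is therefore specified.

Step 1
Reactants: 1 5-bromosalicylaldehyde, 2 chloroacetone
Product: 3 5-bromo-2-(2-oxopropoxy)benzaldehyde
Conditions: K2CO3, KI (cat.), DMF, 0 °C → rt
Reagents that add atoms: none
Why: Williamson ether synthesis, in which the phenoxide displaces halide from the α-halo ketone (iodide-assisted SN2); mild carbonate at room temperature should stop at the ether, because the follow-up aldol condensation to 2-acetyl-5-bromobenzofuran needs heat.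

Step 2
Reactants: 3 5-bromo-2-(2-oxopropoxy)benzaldehyde
Product: 6 1-[(2R,3S)-5-bromo-3-hydroxy-2,3-dihydro-1-benzofuran-2-yl]ethan-1-one, via proline enamine 4 (not isolated), via iminium carboxylate 5 (not isolated)
Conditions: D-proline (30 mol%), DMF, 4 °C → rt; cold neutral work-up; recrystallise
Reagents that add atoms: none
Why: Enamine aldol of the proline type, a known closure for O-acetonyl salicylaldehydes: D-proline condenses with the ketone to enamine 4 on the OCH2 side, its oxygen-bearing carbon adds to the ortho formyl group, and hydrolysis of iminium carboxylate 5 returns the catalyst. The single ring closes in a 5-(enolexo)-exo-trig mode, the enamine double bond lying outside the new O1–C2–C3–C3a–C7a ring. C2 is controlled by the catalyst stereocentre: the carboxylic acid on the pyrrolidine delivers the aldehyde to one face of the (E)-enamine, which for the (R)-catalyst should give 2R. C3 is controlled by the same hydrogen bond, which holds the carbonyl oxygen on the side of the enamine nitrogen, so the new hydroxyl and the C2 acyl carbon end up cis (3S). The step needs use of the OCH2 rather than the CH3 enamine, cis selectivity, enantioselectivity and survival of the β-hydroxy ketone; the substrate favours the first through a five- over a seven-membered closure, its short aryl ether tether allows only the hydrogen-bonded cis arrangement, and neutral conditions at or below room temperature should prevent dehydration to the benzofuran. The bromo aldol is expected to be crystalline, so optical purity should be raisable by recrystallisation.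

Step 3
Reactants: 6 1-[(2R,3S)-5-bromo-3-hydroxy-2,3-dihydro-1-benzofuran-2-yl]ethan-1-one
Product: 7 1-[(2R,3S)-5-bromo-3-{[tert-butyl(dimethyl)silyl]oxy}-2,3-dihydro-1-benzofuran-2-yl]ethan-1-one
Conditions: TBSOTf, 2,6-lutidine, CH2Cl2, −78 °C
Reagents that add atoms: tert-butyldimethylsilyl trifluoromethanesulfonate, CC(C)(C)[Si](C)(C)OS(=O)(=O)C(F)(F)F
Why: Silyl ether formation with a silyl triflate and a hindered pyridine base is fast at −78 °C and should cause no retro-aldol, C2 epimerisation or β-elimination; a silyloxy group is chosen over an acetate because it is a poor leaving group next to the acidic C2–H and is inert to the olefination reagent of step 4.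

Step 4
Reactants: 7 1-[(2R,3S)-5-bromo-3-{[tert-butyl(dimethyl)silyl]oxy}-2,3-dihydro-1-benzofuran-2-yl]ethan-1-one
Product: 8 {[(2S,3S)-5-bromo-2-(prop-1-en-2-yl)-2,3-dihydro-1-benzofuran-3-yl]oxy}(tert-butyl)dimethylsilane
Conditions: Cp2TiMe2, toluene, 65 °C, dark
Reagents that add atoms: dimethyltitanocene Cp2TiMe2, C[Ti](C)(C1C=CC=C1)C1C=CC=C1
Why: Petasis methylenation, in which thermally generated Cp2Ti=CH2 turns the ketone into the 1,1-disubstituted alkene without base, so the configuration at the enolisable C2, the silyl ether and the aryl bromide should be untouched (the descriptor at C2 changes from R to S only through the priority rules).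

Step 5
Reactants: 8 {[(2S,3S)-5-bromo-2-(prop-1-en-2-yl)-2,3-dihydro-1-benzofuran-3-yl]oxy}(tert-butyl)dimethylsilane, 9 N-methoxy-N-methylacetamide
Product: 12 1-[(2S,3S)-3-{[tert-butyl(dimethyl)silyl]oxy}-2-(prop-1-en-2-yl)-2,3-dihydro-1-benzofuran-5-yl]ethan-1-one, via aryllithium 10 (not isolated), via lithium hemiaminal alkoxide 11 (not isolated)
Conditions: n-BuLi, THF, −78 °C; then 9, −78 → 0 °C; aq. NH4Cl
Reagents that add atoms: none
Why: Bromine–lithium exchange followed by Weinreb amide acylation, in which the chelated tetrahedral adduct 11 prevents over-addition and releases the aryl methyl ketone on work-up; the metal-free sequence avoids exposing the allylic aryl ether O1–C2 to zerovalent palladium, which could ionise it.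

Step 6
Reactants: 12 1-[(2S,3S)-3-{[tert-butyl(dimethyl)silyl]oxy}-2-(prop-1-en-2-yl)-2,3-dihydro-1-benzofuran-5-yl]ethan-1-one
Product: 13 (1R)-1-[(2S,3S)-3-{[tert-butyl(dimethyl)silyl]oxy}-2-(prop-1-en-2-yl)-2,3-dihydro-1-benzofuran-5-yl]ethan-1-ol
Conditions: RuCl[(R,R)-TsDPEN](p-cymene) (1 mol%), HCO2H–Et3N (5:2), EtOAc, 30 °C
Reagents that add atoms: none
Why: Noyori asymmetric transfer hydrogenation, in which the bifunctional ruthenium hydride/NH catalyst reduces aryl methyl ketones under catalyst control, the (R,R)-ligand giving the (R)-carbinol; unlike a borane reductant it should leave the isolated alkene alone, and the remote ring stereocentres should not interfere.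

Step 7
Reactants: 13 (1R)-1-[(2S,3S)-3-{[tert-butyl(dimethyl)silyl]oxy}-2-(prop-1-en-2-yl)-2,3-dihydro-1-benzofuran-5-yl]ethan-1-ol, 14 angelic acid
Product: 16 (1R)-1-[(2S,3S)-3-{[tert-butyl(dimethyl)silyl]oxy}-2-(prop-1-en-2-yl)-2,3-dihydro-1-benzofuran-5-yl]ethyl (2Z)-2-methylbut-2-enoate, via mixed anhydride 15 (not isolated)
Conditions: 14, 2,4,6-Cl3C6H2COCl, Et3N, toluene, rt; then 13, toluene, 70 °C
Reagents that add atoms: none
Why: Yamaguchi esterification, in which the alcohol attacks the less hindered angeloyl carbonyl of mixed anhydride 15; omitting a nucleophilic amine catalyst is the usual way to keep the Z double bond from isomerising to the tiglate, and the carbinol configuration is retained because its C–O bond is not broken.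

Step 8
Reactants: 16 (1R)-1-[(2S,3S)-3-{[tert-butyl(dimethyl)silyl]oxy}-2-(prop-1-en-2-yl)-2,3-dihydro-1-benzofuran-5-yl]ethyl (2Z)-2-methylbut-2-enoate
Product: 17 (1R)-1-[(2S,3S)-3-hydroxy-2-(prop-1-en-2-yl)-2,3-dihydro-1-benzofuran-5-yl]ethyl (2Z)-2-methylbut-2-enoate
Conditions: TBAF, AcOH, THF, 0 °C → rt
Reagents that add atoms: none
Why: Fluoride-mediated silyl ether cleavage buffered with acetic acid, a near-neutral desilylation that should neither transesterify nor isomerise the angelate.

Step 9
Reactants: 17 (1R)-1-[(2S,3S)-3-hydroxy-2-(prop-1-en-2-yl)-2,3-dihydro-1-benzofuran-5-yl]ethyl (2Z)-2-methylbut-2-enoate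
Product: 18 (1R)-1-[(2S,3S)-3-(acetyloxy)-2-(prop-1-en-2-yl)-2,3-dihydro-1-benzofuran-5-yl]ethyl (2Z)-2-methylbut-2-enoate
Conditions: Ac2O, pyridine, DMAP (cat.), CH2Cl2, 0 °C
Reagents that add atoms: acetic anhydride, CC(=O)OC(C)=O
Why: Amine-catalysed acylation of the secondary benzylic alcohol under cold, mildly basic conditions; the acetate is introduced only now because, with no carbonyl group left at C2, elimination to the benzofuran is no longer activated.

Step 10
Reactants: 18 (1R)-1-[(2S,3S)-3-(acetyloxy)-2-(prop-1-en-2-yl)-2,3-dihydro-1-benzofuran-5-yl]ethyl (2Z)-2-methylbut-2-enoate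
Product: 20 (1R)-1-[(2S,3S)-3-(acetyloxy)-2-(3-oxoprop-1-en-2-yl)-2,3-dihydro-1-benzofuran-5-yl]ethyl (2Z)-2-methylbut-2-enoate, via allylic alcohol 19 (not isolated)
Conditions: SeO2 (0.5 equiv), t-BuOOH, CH2Cl2, rt; then MnO2, CH2Cl2, rt
Reagents that add atoms: selenium dioxide, O=[Se]=O; tert-butyl hydroperoxide, CC(C)(C)OO
Why: Sharpless-type SeO2/t-BuOOH allylic oxidation (ene reaction, then [2,3]-sigmatropic shift) should oxidise the methyl group of the 1,1-disubstituted alkene in preference to the electron-poor angelate, and MnO2 then oxidises allylic alcohol 19 selectively to the enal without touching esters or stereocentres.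

Compound list
1 | 5-bromosalicylaldehyde (5-bromo-2-hydroxybenzaldehyde) | Oc1ccc(Br)cc1C=O | starting material
2 | chloroacetone (1-chloropropan-2-one) | CC(=O)CCl | starting material
3 | 5-bromo-2-(2-oxopropoxy)benzaldehyde | CC(=O)COc1ccc(Br)cc1C=O | intermediate
4 | (2R)-1-[(1E)-1-(4-bromo-2-formylphenoxy)prop-1-en-2-yl]pyrrolidine-2-carboxylic acid (proline enamine) | OC(=O)[C@H]1CCCN1/C(C)=C/Oc1ccc(Br)cc1C=O | intermediate
5 | (2R)-1-{1-[(2S,3S)-5-bromo-3-hydroxy-2,3-dihydro-1-benzofuran-2-yl]ethylidene}pyrrolidin-1-ium-2-carboxylate (iminium carboxylate) | CC(=[N+]1CCC[C@@H]1C([O-])=O)[C@@H]1Oc2ccc(Br)cc2[C@@H]1O | intermediate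
6 | 1-[(2R,3S)-5-bromo-3-hydroxy-2,3-dihydro-1-benzofuran-2-yl]ethan-1-one (cis) | CC(=O)[C@@H]1Oc2ccc(Br)cc2[C@@H]1O | intermediate
7 | 1-[(2R,3S)-5-bromo-3-{[tert-butyl(dimethyl)silyl]oxy}-2,3-dihydro-1-benzofuran-2-yl]ethan-1-one | CC(=O)[C@@H]1Oc2ccc(Br)cc2[C@@H]1O[Si](C)(C)C(C)(C)C | intermediate
8 | {[(2S,3S)-5-bromo-2-(prop-1-en-2-yl)-2,3-dihydro-1-benzofuran-3-yl]oxy}(tert-butyl)dimethylsilane | C=C(C)[C@@H]1Oc2ccc(Br)cc2[C@@H]1O[Si](C)(C)C(C)(C)C | intermediate
9 | N-methoxy-N-methylacetamide | CON(C)C(C)=O | starting material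
10 | [(2S,3S)-3-{[tert-butyl(dimethyl)silyl]oxy}-2-(prop-1-en-2-yl)-2,3-dihydro-1-benzofuran-5-yl]lithium (aryllithium) | C=C(C)[C@@H]1Oc2ccc([Li])cc2[C@@H]1O[Si](C)(C)C(C)(C)C | intermediate
11 | lithium 1-[(2S,3S)-3-{[tert-butyl(dimethyl)silyl]oxy}-2-(prop-1-en-2-yl)-2,3-dihydro-1-benzofuran-5-yl]-1-[methoxy(methyl)amino]ethan-1-olate (configuration at the new carbon undefined) | C=C(C)[C@@H]1Oc2ccc(C(C)(O[Li])N(C)OC)cc2[C@@H]1O[Si](C)(C)C(C)(C)C | intermediate
12 | 1-[(2S,3S)-3-{[tert-butyl(dimethyl)silyl]oxy}-2-(prop-1-en-2-yl)-2,3-dihydro-1-benzofuran-5-yl]ethan-1-one | C=C(C)[C@@H]1Oc2ccc(C(C)=O)cc2[C@@H]1O[Si](C)(C)C(C)(C)C | intermediate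
13 | (1R)-1-[(2S,3S)-3-{[tert-butyl(dimethyl)silyl]oxy}-2-(prop-1-en-2-yl)-2,3-dihydro-1-benzofuran-5-yl]ethan-1-ol | C=C(C)[C@@H]1Oc2ccc([C@@H](C)O)cc2[C@@H]1O[Si](C)(C)C(C)(C)C | intermediate
14 | angelic acid, (2Z)-2-methylbut-2-enoic acid | C/C=C(C)\C(O)=O | starting material
15 | (2Z)-2-methylbut-2-enoic 2,4,6-trichlorobenzoic anhydride (mixed anhydride) | C/C=C(C)\C(=O)OC(=O)c1c(Cl)cc(Cl)cc1Cl | intermediate
16 | (1R)-1-[(2S,3S)-3-{[tert-butyl(dimethyl)silyl]oxy}-2-(prop-1-en-2-yl)-2,3-dihydro-1-benzofuran-5-yl]ethyl (2Z)-2-methylbut-2-enoate | C=C(C)[C@@H]1Oc2ccc([C@@H](C)OC(=O)/C(C)=C\C)cc2[C@@H]1O[Si](C)(C)C(C)(C)C | intermediate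
17 | (1R)-1-[(2S,3S)-3-hydroxy-2-(prop-1-en-2-yl)-2,3-dihydro-1-benzofuran-5-yl]ethyl (2Z)-2-methylbut-2-enoate | C=C(C)[C@@H]1Oc2ccc([C@@H](C)OC(=O)/C(C)=C\C)cc2[C@@H]1O | intermediate
18 | (1R)-1-[(2S,3S)-3-(acetyloxy)-2-(prop-1-en-2-yl)-2,3-dihydro-1-benzofuran-5-yl]ethyl (2Z)-2-methylbut-2-enoate | C=C(C)[C@@H]1Oc2ccc([C@@H](C)OC(=O)/C(C)=C\C)cc2[C@@H]1OC(C)=O | intermediate
19 | (1R)-1-[(2S,3S)-3-(acetyloxy)-2-(3-hydroxyprop-1-en-2-yl)-2,3-dihydro-1-benzofuran-5-yl]ethyl (2Z)-2-methylbut-2-enoate (allylic alcohol) | C=C(CO)[C@@H]1Oc2ccc([C@@H](C)OC(=O)/C(C)=C\C)cc2[C@@H]1OC(C)=O | intermediate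
20 | (1R)-1-[(2S,3S)-3-(acetyloxy)-2-(3-oxoprop-1-en-2-yl)-2,3-dihydro-1-benzofuran-5-yl]ethyl (2Z)-2-methylbut-2-enoate | C=C(C=O)[C@@H]1Oc2ccc([C@@H](C)OC(=O)/C(C)=C\C)cc2[C@@H]1OC(C)=O | target

Total step count: 10
Longest linear sequence: 10 steps (1 to 20)

Steps most likely to fail

Step 2. The enamine addition may show insufficient facial selectivity, so that the cis aldol forms with an optical purity that recrystallisation of 6 cannot raise far enough; slow dehydration to the aromatic benzofuran would make this worse on long reaction times. The fallback moves the final control of the ring configuration from amine catalysis to an enzyme. Material of modest optical purity is carried on unchanged to 17, where the (R)-configured side chain makes the minor ring antipode a diastereomer. Setting out from 17, the acetylation with acetic anhydride is replaced by a lipase-catalysed acetylation (immobilised Candida antarctica lipase B, vinyl acetate, tert-butyl methyl ether, 30 °C). The empirical preference of such lipases for cyclic benzylic alcohols corresponds to the (3S) carbinol, so the wanted isomer should be acetylated selectively and the unreacted diastereomer removed as an alcohol by chromatography. The way returns to the route at 18 and makes no new compound (F0).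

Step 10. Hydrogen abstraction at C2–H may compete with that at the methyl group, the oxidation may over-run, and the acidic selenium species may ionise the C3 acetate and trigger aromatisation. The fallback, setting out from 18, separates functionalisation from oxidation. An ene-type allylic chlorination with N-chlorosuccinimide and catalytic PhSeCl in CH2Cl2 at room temperature should give the rearranged allylic chloride (1R)-1-[(2S,3S)-3-(acetyloxy)-2-(3-chloroprop-1-en-2-yl)-2,3-dihydro-1-benzofuran-5-yl]ethyl (2Z)-2-methylbut-2-enoate F1. A Kornblum-type oxidation with N-methylmorpholine N-oxide in acetonitrile (substitution by the N-oxide oxygen, then elimination) then converts the allylic chloride into the enal, and the way returns to the route at 20.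

Step 7. The Z double bond of the acyl donor may isomerise to the E (tigloyl) form during activation and heating, and the p-alkoxybenzylic carbinol may ionise at 70 °C. The fallback forms the ester C–O bond by substitution at carbon instead of acyl transfer. Setting out from 12, transfer hydrogenation with the antipodal catalyst RuCl[(S,S)-TsDPEN](p-cymene) in HCO2H–Et3N gives (1S)-1-[(2S,3S)-3-{[tert-butyl(dimethyl)silyl]oxy}-2-(prop-1-en-2-yl)-2,3-dihydro-1-benzofuran-5-yl]ethan-1-ol F2. A Mitsunobu reaction with angelic acid 14 (PPh3, diisopropyl azodicarboxylate, toluene, 0 °C) then installs the angelate with inversion under neutral conditions at low temperature, which are known to preserve the Z geometry. The way returns to the route at 16.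

Further compounds
F0 | step 2 | none | none
F1 | step 10 | (1R)-1-[(2S,3S)-3-(acetyloxy)-2-(3-chloroprop-1-en-2-yl)-2,3-dihydro-1-benzofuran-5-yl]ethyl (2Z)-2-methylbut-2-enoate | C=C(CCl)[C@@H]1Oc2ccc([C@@H](C)OC(=O)/C(C)=C\C)cc2[C@@H]1OC(C)=O
F2 | step 7 | (1S)-1-[(2S,3S)-3-{[tert-butyl(dimethyl)silyl]oxy}-2-(prop-1-en-2-yl)-2,3-dihydro-1-benzofuran-5-yl]ethan-1-ol | C=C(C)[C@@H]1Oc2ccc([C@H](C)O)cc2[C@@H]1O[Si](C)(C)C(C)(C)C
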